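The numbers in the tables come from a simulation with made-up constants; the scatter is artificial.

Wednesday's run could not show me what the catalyst does: it held one charge, 240 mM, and the new flask holds 160 mM. That part of my reckoning was a guess.

- Wednesday's: substrate 2 M; solid reagent 1 M; catalyst 240 mM; run made earlier
- flask: substrate 2.0 M; solid reagent 1.00 M; catalyst 160 mM; time 40 min

- Wednesday's (time / min: product / %): 1.50: 2; 3.00: 1; 5.00: 11; 6.00: 10; 8.00: 14; 10.0: 17; 12.0: 22

(standard deviation of a reading: 2 percentage points)

- given per volume of solution although it is solid: solid reagent
- at the start none of the solid reagent is in solution
- no earlier run changes the charge of catalyst; that part of a forecast is a guess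

- west: doubling the dissolution coefficient of the solid reagent, all else as stated
- east: doubling the amount of catalyst, all else as stated
- south: doubling the solubility of the solid reagent, all else as stated

* the product standing at 40 min, as a percentage of the substrate charged
* the change that raises the amount of product at 40 min, in percent of the substrate charged most ("none" if none brings more than 2 percentage points) (west / east / south / none)
* amount of product at 40 min, in percent of the substrate charged, after east

I built the new flask up one process at a time. First I took the main step by itself. Wednesday's last reading, 22% at 12.0 min, gave a slope of 0.0183 /min as a fraction of the substrate charged, and that reading carries a scatter of 2 percentage points. I assumed the slope scales with catalyst. That gave 0.0122 /min for the new flask, and a straight line reached 48.9% at 40 min.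

Then I added the solid reagent. I assumed it reacts one to one with substrate, which made it the limiting reagent, with a ceiling of 50.0%. Dividing the ceiling by the slope gave 40.9 min. That is the crossing time, where the straight line meets the ceiling and control passes from rate to charge. It lay beside the asked time.

Last came the slowing, which I could not read from Wednesday's run. I committed to a figure somewhat below 48.9% for the new flask. With doubled catalyst the crossing moved to 20.5 min, earlier than the asked time, so I chose east.

The forecast gave 41%, within 33% to 50%, and 48% after east, within 41% to 56%. It chose south, holding that “Doubling solubility raises the rate under either limit”. There my choice differed.

The new flask gave 41.1%, and 46.2% after east. East gained 5.1 points, south 0.97 points and west 0.88 points, so the best change was east.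

    solid reagent ⇌ coupling partner, rate k1*(cs1 - [coupling partner]) while solid is left; crystals form when [coupling partner] > cs1 (solubility = 1.80 M, k = 0.0600 /min)
    substrate + coupling partner + catalyst ⇌ catalyst + product (K = 18.0 /M, k = 0.240 /M²/min)

The solid reagent dissolves into the coupling partner, which is what reacts. At 40 min the new flask stood at 82.2% of its ceiling, and its crossing time was 40.9 min. A neighbouring flask held 0.60 M of solid reagent, all else as in the new flask. Its ceiling was 30.0%, and at the same assumed slope its crossing time was 24.5 min, earlier than the asked time. Its product stood at 26.3% at 40 min, a larger share of its ceiling than in the new flask: 87.7%.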